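## Retrosynthetic overview

- The strategy rests on C2 of the 4-pyranone (ring C). It is bonded to O1, C3 and the doubly ortho-substituted C1' of ring B, sits at the carboxylic oxidation level, and is therefore traced back to carbon monoxide.
- Key disconnection: C2–C3 and C2–C1' are cut together. This gives the ring A methyl ketone (O8a as MOM ether, O6 as benzyl ether), CO and the ring B iodide (2'-O as benzyl ether). In the forward direction these are joined by a palladium-catalysed carbonylative ketone α-arylation to an open-chain 1,3-diketone.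
- Ring C is the only ring that is built. It closes last through O1–C2 by acid treatment (MOM loss, cyclodehydration), and the two benzyl ethers are then hydrogenolysed.
- Ring A ketone: 1,2,3,5-tetramethoxybenzene, acetylation with ortho-demethylation, Elbs para-hydroxylation, benzylation of the free 5-OH, MOM protection.
- Ring B iodide: 3-methoxyphenol, benzyl ether, lithiation between the two oxygens, iodine quench.

Key step: step 7

Remark on the chemistry: the target has no stereocentre, so no stereocontrol is required; 1,2,3,5-tetramethoxybenzene is taken as a purchasable arene.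

## Route

Step 1
Reactants: 1 1,2,3,5-tetramethoxybenzene
Product: 3 1-(2-hydroxy-3,4,6-trimethoxyphenyl)ethanone, via 1-(2,3,4,6-tetramethoxyphenyl)ethanone 2 (not isolated)
Conditions: AcCl, AlCl3 (3 equiv), Et2O, 0 °C to reflux; aq HCl
Reagents that add atoms: acetyl chloride, CC(Cl)=O
Why: Friedel–Crafts acylation takes place at one of the two equivalent free ring positions, and AlCl3 held by the new carbonyl group then cleaves the ortho methoxyl squeezed between the acetyl group and a neighbouring methoxyl (chelation-controlled ortho-demethylation), so the hydrogen-bonded phenol 3 should result.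

Step 2
Reactants: 3 1-(2-hydroxy-3,4,6-trimethoxyphenyl)ethanone
Product: 5 1-(2,5-dihydroxy-3,4,6-trimethoxyphenyl)ethanone, via potassium aryl sulfate 4 (not isolated)
Conditions: K2S2O8, aq NaOH, 15–20 °C; then HCl, Na2SO3, 90 °C
Reagents that add atoms: potassium peroxodisulfate, [K+].[K+].[O-]S(=O)(=O)OOS(=O)(=O)[O-]
Why: Elbs persulfate oxidation, in which the phenolate attacks a peroxide oxygen through its para carbon (the only unsubstituted ring position) and the aryl sulfate 4 is hydrolysed by hot acid to the hydroquinone.

Step 3
Reactants: 5 1-(2,5-dihydroxy-3,4,6-trimethoxyphenyl)ethanone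
Product: 6 1-[3-(benzyloxy)-6-hydroxy-2,4,5-trimethoxyphenyl]ethanone
Conditions: BnBr (1.05 equiv), K2CO3, acetone, reflux, N2
Reagents that add atoms: benzyl bromide, BrCc1ccccc1
Why: Williamson etherification is expected at the 5-OH only, because the 2-OH is held in a hydrogen bond to the acetyl carbonyl and reacts far more slowly with a weak base and one equivalent of halide.

Step 4
Reactants: 6 1-[3-(benzyloxy)-6-hydroxy-2,4,5-trimethoxyphenyl]ethanone
Product: 7 1-[3-(benzyloxy)-2,4,5-trimethoxy-6-(methoxymethoxy)phenyl]ethanone
Conditions: NaH (1.1 equiv), MOMCl, DMF, 0 °C to rt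
Reagents that add atoms: chloromethyl methyl ether, COCCl
Why: Williamson-type O-alkylation, in which NaH breaks the chelate and the phenoxide is alkylated on oxygen by the reactive α-chloro ether, leaving O8a as the only acid-labile position of the fragment.

Step 5
Reactants: 8 3-methoxyphenol
Product: 9 1-(benzyloxy)-3-methoxybenzene
Conditions: BnBr, K2CO3, acetone, reflux
Reagents that add atoms: benzyl bromide, BrCc1ccccc1
Why: Williamson ether synthesis on an unhindered phenol.

Step 6
Reactants: 9 1-(benzyloxy)-3-methoxybenzene
Product: 11 1-(benzyloxy)-2-iodo-3-methoxybenzene, via aryllithium 10 (not isolated)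
Conditions: n-BuLi, Et2O, 0 °C to rt; then I2, THF, −78 °C to rt
Reagents that add atoms: iodine, II
Why: Directed ortho-metalation, in which the proton between the two ether oxygens is the most acidic ring proton and is removed by n-BuLi coordinated to both oxygens, the aryllithium then being trapped by iodine; the low-polarity medium limits benzylic deprotonation.

Step 7
Reactants: 7 1-[3-(benzyloxy)-2,4,5-trimethoxy-6-(methoxymethoxy)phenyl]ethanone; 11 1-(benzyloxy)-2-iodo-3-methoxybenzene (1.2 equiv); 12 carbon monoxide
Product: 13 1-[3-(benzyloxy)-2,4,5-trimethoxy-6-(methoxymethoxy)phenyl]-3-[2-(benzyloxy)-6-methoxyphenyl]propane-1,3-dione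
Conditions: Pd(dba)2 (5 mol %), Xantphos (5 mol %), NaN(SiMe3)2 (2.2 equiv), CO (5 bar), dioxane, 80 °C; aq NH4Cl
Reagents that add atoms: none
Why: Zerovalent palladium carrying Xantphos inserts into the C–I bond of 11, CO inserts into the aryl–palladium bond to give an aroylpalladium iodide (this makes C2–C1'), the sodium enolate of 7 replaces iodide, and reductive elimination from the C-bound aroyl(enolate)palladium complex makes C2–C3 and returns zerovalent palladium. The closest known reaction type is the palladium-catalysed carbonylative α-arylation of aryl methyl ketones with aryl iodides to 1,3-diketones. No ring is closed and no stereocentre is formed. The step needs carbonylative C-acylation to win over direct α-arylation and over O-acylation: the two ortho substituents of 11 slow enolate transfer and reductive elimination at the arylpalladium stage, whereas CO insertion moves the metal one atom away from the crowded ring, and CO pressure together with the wide bite angle of Xantphos keeps the aroyl complex populated and speeds its reductive elimination. The methyl group of 7 is the only enolisable position and stands clear of its fully substituted ring, and the second equivalent of base stores the product as its diketonate, which stops a second acylation. The MOM, benzyl and methyl ethers are inert to the base and to the catalyst.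

Step 8
Reactants: 13 1-[3-(benzyloxy)-2,4,5-trimethoxy-6-(methoxymethoxy)phenyl]-3-[2-(benzyloxy)-6-methoxyphenyl]propane-1,3-dione
Product: 15 6-(benzyloxy)-2-[2-(benzyloxy)-6-methoxyphenyl]-5,7,8-trimethoxy-4H-chromen-4-one, via hydroxy diketone 14 (not isolated)
Conditions: HCl (methanolic), MeOH/THF, 60 °C
Reagents that add atoms: none
Why: Acid cleaves the MOM acetal, the freed O8a hydroxyl adds to the ring B carbonyl (6-exo-trig hemiketal formation) and loss of water gives the 4-pyranone; O8a is the only free phenol, so the cyclodehydration can run in one direction only, and aryl benzyl and methyl ethers are stable to these conditions.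

Step 9
Reactants: 15 6-(benzyloxy)-2-[2-(benzyloxy)-6-methoxyphenyl]-5,7,8-trimethoxy-4H-chromen-4-one
Product: 16 6-hydroxy-2-(2-hydroxy-6-methoxyphenyl)-5,7,8-trimethoxy-4H-chromen-4-one (6,2'-dihydroxy-5,7,8,6'-tetramethoxyflavone)
Conditions: H2 (1 atm), 10% Pd/C, EtOAc/MeOH, rt
Reagents that add atoms: none
Why: Catalytic hydrogenolysis cleaves both benzylic C–O bonds, while the chromone double bond (a vinylogous ester) and the aryl methyl ethers are not expected to react at atmospheric pressure.

## Compound list

1 | 1,2,3,5-tetramethoxybenzene | COc1cc(OC)c(OC)c(OC)c1 | starting material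
2 | 1-(2,3,4,6-tetramethoxyphenyl)ethanone | CC(=O)c1c(OC)c(OC)c(OC)cc1OC | intermediate
3 | 1-(2-hydroxy-3,4,6-trimethoxyphenyl)ethanone | CC(=O)c1c(O)c(OC)c(OC)cc1OC | intermediate
4 | potassium 3-acetyl-4-hydroxy-2,5,6-trimethoxyphenyl sulfate | CC(=O)c1c(O)c(OC)c(OC)c(OS(=O)(=O)[O-])c1OC.[K+] | intermediate
5 | 1-(2,5-dihydroxy-3,4,6-trimethoxyphenyl)ethanone | CC(=O)c1c(O)c(OC)c(OC)c(O)c1OC | intermediate
6 | 1-[3-(benzyloxy)-6-hydroxy-2,4,5-trimethoxyphenyl]ethanone | CC(=O)c1c(O)c(OC)c(OC)c(OCc2ccccc2)c1OC | intermediate
7 | 1-[3-(benzyloxy)-2,4,5-trimethoxy-6-(methoxymethoxy)phenyl]ethanone | CC(=O)c1c(OCOC)c(OC)c(OC)c(OCc2ccccc2)c1OC | intermediate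
8 | 3-methoxyphenol | COc1cccc(O)c1 | starting material
9 | 1-(benzyloxy)-3-methoxybenzene | COc1cccc(OCc2ccccc2)c1 | intermediate
10 | [2-(benzyloxy)-6-methoxyphenyl]lithium | [Li]c1c(OC)cccc1OCc1ccccc1 | intermediate
11 | 1-(benzyloxy)-2-iodo-3-methoxybenzene | COc1cccc(OCc2ccccc2)c1I | intermediate
12 | carbon monoxide | [C-]#[O+] | starting material
13 | 1-[3-(benzyloxy)-2,4,5-trimethoxy-6-(methoxymethoxy)phenyl]-3-[2-(benzyloxy)-6-methoxyphenyl]propane-1,3-dione | COCOc1c(OC)c(OC)c(OCc2ccccc2)c(OC)c1C(=O)CC(=O)c1c(OC)cccc1OCc1ccccc1 | intermediate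
14 | 1-[3-(benzyloxy)-6-hydroxy-2,4,5-trimethoxyphenyl]-3-[2-(benzyloxy)-6-methoxyphenyl]propane-1,3-dione | Oc1c(OC)c(OC)c(OCc2ccccc2)c(OC)c1C(=O)CC(=O)c1c(OC)cccc1OCc1ccccc1 | intermediate
15 | 6-(benzyloxy)-2-[2-(benzyloxy)-6-methoxyphenyl]-5,7,8-trimethoxy-4H-chromen-4-one | COc1cccc(OCc2ccccc2)c1-c1cc(=O)c2c(OC)c(OCc3ccccc3)c(OC)c(OC)c2o1 | intermediate
16 | 6-hydroxy-2-(2-hydroxy-6-methoxyphenyl)-5,7,8-trimethoxy-4H-chromen-4-one | COc1cccc(O)c1-c1cc(=O)c2c(OC)c(O)c(OC)c(OC)c2o1 | target

## Step count and risks

Total step count: 9 steps.
Longest linear sequence: 7 steps (steps 1, 2, 3, 4, 7, 8, 9).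

Steps most likely to fail:

**Step 7 (carbonylative α-arylation).** Oxidative addition of the electron-rich, doubly ortho-substituted iodide may be slowed when CO saturates zerovalent palladium. Direct α-arylation without CO uptake, or acylation of the enolate on oxygen, may also divert material. The fallback is a Baker–Venkataraman acyl transfer and sets out from 9 and 6. Aryllithium 10, generated from 9 as in step 6, would be quenched with CO2 to give 2-(benzyloxy)-6-methoxybenzoic acid F1. (COCl)2 with catalytic DMF in CH2Cl2 should convert this into 2-(benzyloxy)-6-methoxybenzoyl chloride F2. Acylation of phenol 6 (pyridine, DMAP, 60 °C) should give 2-acetyl-4-(benzyloxy)-3,5,6-trimethoxyphenyl 2-(benzyloxy)-6-methoxybenzoate F3. KOH in pyridine at 50 °C should then move the aroyl group from oxygen to the enolate carbon. The fallback comes back to the route at hydroxy diketone 14, which is cyclodehydrated under the acid conditions of step 8.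

**Step 2 (Elbs oxidation).** Conversion of the chelated phenolate may be low, and one-electron over-oxidation of the electron-rich ring by persulfate may consume material. The fallback sets out from 3. Teuber oxidation with Fremy's salt K2[ON(SO3)2] (aq KH2PO4/acetone, rt) should give 2-acetyl-3,5,6-trimethoxycyclohexa-2,5-diene-1,4-dione F4. Reduction of the quinone with Na2S2O4 (water/EtOAc) then comes back to the route at hydroquinone 5.

**Step 6 (ring lithiation of the benzyl ether).** Deprotonation at the benzylic CH2 may compete with ring lithiation and lead on to a [1,2]-Wittig rearrangement. The fallback sets out from 8 and uses a MOM ether as the directing group. MOMCl and iPr2NEt in CH2Cl2 should give 1-methoxy-3-(methoxymethoxy)benzene F5. n-BuLi in THF at 0 °C should give [2-methoxy-6-(methoxymethoxy)phenyl]lithium F6, which iodine converts into 2-iodo-1-methoxy-3-(methoxymethoxy)benzene F7. HCl in MeOH should free 2-iodo-3-methoxyphenol F8, and benzylation (BnBr, K2CO3, acetone) comes back to the route at iodide 11.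

## Further compounds

F1 | step 7 | 2-(benzyloxy)-6-methoxybenzoic acid | COc1cccc(OCc2ccccc2)c1C(=O)O
F2 | step 7 | 2-(benzyloxy)-6-methoxybenzoyl chloride | COc1cccc(OCc2ccccc2)c1C(Cl)=O
F3 | step 7 | 2-acetyl-4-(benzyloxy)-3,5,6-trimethoxyphenyl 2-(benzyloxy)-6-methoxybenzoate | CC(=O)c1c(OC(=O)c2c(OC)cccc2OCc2ccccc2)c(OC)c(OC)c(OCc2ccccc2)c1OC
F4 | step 2 | 2-acetyl-3,5,6-trimethoxycyclohexa-2,5-diene-1,4-dione | CC(=O)C1=C(OC)C(=O)C(OC)=C(OC)C1=O
F5 | step 6 | 1-methoxy-3-(methoxymethoxy)benzene | COCOc1cccc(OC)c1
F6 | step 6 | [2-methoxy-6-(methoxymethoxy)phenyl]lithium | [Li]c1c(OC)cccc1OCOC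
F7 | step 6 | 2-iodo-1-methoxy-3-(methoxymethoxy)benzene | COCOc1cccc(OC)c1I
F8 | step 6 | 2-iodo-3-methoxyphenol | COc1cccc(O)c1I
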